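In a one-step, first-order world L turns into E and the percentages do not depend on the charge. South and east do share one curve up to 3.00 min, with L at 67.3 % against 66.4 %, but at 4.00 min the east run shows J at 6.5 %.

| flask | L | remark | time |
|---|---|---|---|
| south | 0.050 M | run made earlier |  |
| east | 0.20 M | run made earlier |  |
| flask | 0.10 M |  | 5.0 min |

| run | time / min | E / % | J / % | L / % |
|---|---|---|---|---|
| south | 0.500 | 9.1 | 0.4 | 92.2 |
| south | 1.50 | 21.1 | 0.4 | 78.9 |
| south | 3.00 | 34.2 | 0 | 67.3 |
| south | 4.00 | 37.1 | 0.7 | 61.8 |
| south | 6.00 | 42.8 | 0 | 56.5 |
| east | 0.500 | 8.1 | 0.3 | 91.3 |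
| east | 1.50 | 20.5 | 0 | 79.1 |
| east | 3.00 | 32.2 | 0 | 66.4 |
| east | 4.00 | 38.7 | 6.5 | 61.6 |
| east | 6.00 | 46.2 | 13.6 | 54.6 |

(each reading ± 0.5 percentage points)

- E is meant together with its J
- solid, in amounts per volume of the solution: J
- the numbers in the tables scatter by 0.5 percentage points (one standard deviation)

1. the E and J together standing at 5.0 min, as a percentage of the L charged
2. concentration of E in solution at 5.0 min, in percent of saturation

The E column counts J too, so E minus J is dissolved E. The two east readings with J present average 0.0648 M, our reading of the saturation concentration (solubility), the [E] the east run holds while J stands. Our own reckoning takes the mean of the south and east E readings at 4.00 min and 6.00 min, 41.2 % for 5.0 min. In the flask that makes [E] 0.0412 M, 63.6 % of saturation, and since this is less than the saturation concentration, we expect no J.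

The forecast gives 41.2 % (40.2 % to 42.2 %) and 64.5 % (60 % to 68 %), holding that “At 0.10 M, E can reach at most about 0.05 M, which is below saturation, so no J forms”.

The flask gives 40.8 % and 62.8 %, with J at 0 %, both inside the forecast's ranges.

    L ⇌ E (K = 0.916, k = 0.184 min⁻¹)
    J ⇌ E, rate k2*(cs2 - [E]) while solid is left; crystals form when [E] > cs2 (solubility = 0.0650 M, k = 19.8 min⁻¹)

A neighbour flask charged with 0.17 M of L stands at E 41.0 % at 5.00 min, with J 2.62 % counted in it. Its E and J together come to 0.0697 M, more than our saturation reading, and J stands in that neighbour flask. The flask itself is still moving at 5.0 min, with L at 59.2 %. At 50.0 min L stands at 52.2 % and E and J together at 47.8 %, a further 7 percentage points. There [E] is 0.0478 M, 73.8 % of our saturation reading, and J stands at 0 %.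

The numbers in the tables are simulated for substances that don't exist; the scatter is artificial.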